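**Plan**

- Retrosynthesis: both primary alcohols go back to methyl esters (one reduction at the end); the C5–alkenyl bond is cut to a 5-bromide and methyl acrylate (Heck); the C2–C3 bond of the dihydrofuran ring is cut to an α-diazo arylacetate whose ortho oxygen carries a 3,4,5-trimethoxybenzyl group; the O–CH2 and C5–Br bonds lead back to methyl 2-(2-hydroxyphenyl)acetate.
- Enabling feature: C3 is benzylic to ring A (the benzo ring) and bears a carbon that can be an ester, so C3 can be a donor/acceptor carbene carbon. C2 is an O1–CH(aryl) carbon; in the precursor its O1–CH2–Ar hydrogens are activated by O1 and by the trimethoxyphenyl ring and lie 1,5 to C3 across C3a–C7a–O1.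
- Forward: ring A is bought; bromination, O-benzylation and diazo transfer build the precursor; the dihydrofuran ring is closed by an enantioselective intramolecular carbene C–H insertion (C2–C3 bond and both stereocentres in one event). The side chain is attached afterwards by Heck reaction, so that no alkene is present when the carbene forms, and both esters are reduced together.
- Stereochemistry: C2 (R) comes from the chiral dirhodium carboxylate in the insertion; C3 is relayed from C2 by thermodynamic cis-to-trans epimerisation of the ester; the E alkene comes from the syn-insertion/syn-β-hydride elimination of the Heck reaction.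

Key step: step 4

Assumption (remark on the chemistry): Rh2(S-PTTL)4 is expected to give the 2R series with this 2-benzyloxyphenyl diazoacetate; should the 2S series form, the mirror-image catalyst Rh2(R-PTTL)4 is used with no other change.

**Route**

Step 1
Reactants: 1 methyl 2-(2-hydroxyphenyl)acetate
Product: 2 methyl 2-(5-bromo-2-hydroxyphenyl)acetate
Conditions: NBS (1.05 equiv), MeCN, −10 to 0 °C
Reagents that add atoms: N-bromosuccinimide, O=C1CCC(=O)N1Br
Why: Electrophilic aromatic bromination of a phenol, in which the hydroxyl group directs the bromine to the free para position (C5) in polar MeCN at low temperature and the CH2CO2Me group is not touched under ionic conditions.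

Step 2
Reactants: 2 methyl 2-(5-bromo-2-hydroxyphenyl)acetate; 3 5-(chloromethyl)-1,2,3-trimethoxybenzene (3,4,5-trimethoxybenzyl chloride)
Product: 4 methyl 2-{5-bromo-2-[(3,4,5-trimethoxyphenyl)methoxy]phenyl}acetate
Conditions: K2CO3 (2 equiv), n-Bu4NI (5 mol %), DMF, rt to 50 °C
Reagents that add atoms: none
Why: Williamson ether synthesis, the phenoxide displacing the benzylic chloride (iodide-assisted SN2) while K2CO3 is too weak to deprotonate the arylacetate CH2.

Step 3
Reactants: 4 methyl 2-{5-bromo-2-[(3,4,5-trimethoxyphenyl)methoxy]phenyl}acetate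
Product: 5 methyl 2-{5-bromo-2-[(3,4,5-trimethoxyphenyl)methoxy]phenyl}-2-diazoacetate
Conditions: p-ABSA (1.3 equiv), DBU (1.5 equiv), MeCN, 0 °C to rt
Reagents that add atoms: 4-acetamidobenzenesulfonyl azide (p-ABSA), CC(=O)Nc1ccc(cc1)S(=O)(=O)N=[N+]=[N-]
Why: Regitz diazo transfer, in which DBU forms the aryl-stabilised ester enolate, which attacks the terminal nitrogen of the sulfonyl azide and fragments to the aryldiazoacetate and the sulfonamide.

Step 4
Reactants: 5 methyl 2-{5-bromo-2-[(3,4,5-trimethoxyphenyl)methoxy]phenyl}-2-diazoacetate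
Product: 6 methyl (2R,3S)-5-bromo-2-(3,4,5-trimethoxyphenyl)-2,3-dihydro-1-benzofuran-3-carboxylate (2,3-cis)
Conditions: Rh2(S-PTTL)4 [dirhodium tetrakis(N-phthaloyl-(S)-tert-leucinate)] (1 mol %), toluene, −60 °C
Reagents that add atoms: none
Why: The dirhodium tetracarboxylate (divalent rhodium) takes N2 from 5 to give a catalyst-bound donor/acceptor carbene at the future C3 (donor: ring A; acceptor: CO2Me), and this electrophilic carbon inserts into one benzylic C–H bond of the O–CH2–Ar group through a concerted, asynchronous three-centre transition state with hydride-shift character, with retention at the carbon that becomes C2 and release of the catalyst. The closest known reaction type is the enantioselective intramolecular C–H insertion of α-aryl-α-diazoacetates carrying an ortho benzyloxy group under chiral dirhodium carboxylate catalysis, which gives cis-2-aryl-2,3-dihydrobenzofuran-3-carboxylates. The dihydrofuran ring closes by 1,5-insertion (from the carbene carbon C3 through C3a, C7a and O1 to C2), that is through a five-membered cyclic transition state, the C3a–C7a bond of ring A holding the two reacting carbons on the same side. C2 is controlled by the catalyst: the chiral pocket of the four N-phthaloyl-(S)-tert-leucinate ligands pairs one face of the carbene with one of the two enantiotopic benzylic hydrogens, which should give 2R. C3 is set in the same transition state with the ester cis to the trimethoxyphenyl group (3S); this centre is under kinetic control here and is reset on purpose in step 5, so only the selectivity at C2 has to be high. The step needs insertion at O–CH2 in preference to addition to the electron-rich trimethoxyphenyl ring (a seven-membered transition state), to insertion into the OMe groups and to carbene dimerisation; the α-oxygen and benzylic activation of the reacting C–H bond, its 1,5 placement, the moderated reactivity of the donor/acceptor carbene at −60 °C and the inertness of the aryl bromide should secure this.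

Step 5
Reactants: 6 methyl (2R,3S)-5-bromo-2-(3,4,5-trimethoxyphenyl)-2,3-dihydro-1-benzofuran-3-carboxylate
Product: 7 methyl (2R,3R)-5-bromo-2-(3,4,5-trimethoxyphenyl)-2,3-dihydro-1-benzofuran-3-carboxylate (2,3-trans)
Conditions: NaOMe (0.3 equiv), MeOH–THF, 0 °C to rt; AcOH quench
Reagents that add atoms: none
Why: Base-mediated epimerisation through the ester enolate, which should converge on the thermodynamically preferred 2,3-trans isomer (aryl and ester on opposite faces of the five-membered ring) while C2, which is not acidic, keeps the configuration set in step 4 and methoxide in methanol makes any transesterification degenerate.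

Step 6
Reactants: 7 methyl (2R,3R)-5-bromo-2-(3,4,5-trimethoxyphenyl)-2,3-dihydro-1-benzofuran-3-carboxylate; 8 methyl acrylate
Product: 9 methyl (2R,3R)-5-[(1E)-3-methoxy-3-oxoprop-1-en-1-yl]-2-(3,4,5-trimethoxyphenyl)-2,3-dihydro-1-benzofuran-3-carboxylate
Conditions: 8 (2 equiv), Pd2(dba)3 (1.5 mol %), [HP(t-Bu)3]BF4 (6 mol %), Cy2NMe (1.2 equiv), 1,4-dioxane, rt to 50 °C
Reagents that add atoms: none
Why: Mizoroki–Heck reaction, in which zerovalent palladium with the bulky electron-rich phosphine adds oxidatively to the electron-rich aryl bromide, the arylpalladium adds syn across the acrylate at its β-carbon and syn β-hydride elimination gives the E-cinnamate, the mild amine base and temperature leaving the trans ester stereocentres alone.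

Step 7
Reactants: 9 methyl (2R,3R)-5-[(1E)-3-methoxy-3-oxoprop-1-en-1-yl]-2-(3,4,5-trimethoxyphenyl)-2,3-dihydro-1-benzofuran-3-carboxylate
Product: 10 (2E)-3-[(2R,3S)-3-(hydroxymethyl)-2-(3,4,5-trimethoxyphenyl)-2,3-dihydro-1-benzofuran-5-yl]prop-2-en-1-ol (target)
Conditions: i-Bu2AlH (6 equiv), CH2Cl2, −78 to 0 °C; aqueous potassium sodium tartrate (KNaC4H4O6) work-up
Reagents that add atoms: none
Why: Hydride reduction of both esters with an electrophilic aluminium hydride, which should reduce the conjugated ester by 1,2-addition to the E-allylic alcohol without touching the alkene and the C3 ester to the hydroxymethyl group, no stereocentre being involved (the descriptor at C3 changes from R to S only through the priority rules).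

**Compound list**

1 | methyl 2-(2-hydroxyphenyl)acetate | COC(=O)Cc1ccccc1O | starting material
2 | methyl 2-(5-bromo-2-hydroxyphenyl)acetate | COC(=O)Cc1cc(Br)ccc1O | intermediate
3 | 5-(chloromethyl)-1,2,3-trimethoxybenzene (3,4,5-trimethoxybenzyl chloride) | COc1cc(CCl)cc(OC)c1OC | starting material
4 | methyl 2-{5-bromo-2-[(3,4,5-trimethoxyphenyl)methoxy]phenyl}acetate | COC(=O)Cc1cc(Br)ccc1OCc1cc(OC)c(OC)c(OC)c1 | intermediate
5 | methyl 2-{5-bromo-2-[(3,4,5-trimethoxyphenyl)methoxy]phenyl}-2-diazoacetate | COC(=O)C(=[N+]=[N-])c1cc(Br)ccc1OCc1cc(OC)c(OC)c(OC)c1 | intermediate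
6 | methyl (2R,3S)-5-bromo-2-(3,4,5-trimethoxyphenyl)-2,3-dihydro-1-benzofuran-3-carboxylate (cis) | COc1cc([C@@H]2Oc3ccc(Br)cc3[C@@H]2C(=O)OC)cc(OC)c1OC | intermediate
7 | methyl (2R,3R)-5-bromo-2-(3,4,5-trimethoxyphenyl)-2,3-dihydro-1-benzofuran-3-carboxylate (trans) | COc1cc([C@@H]2Oc3ccc(Br)cc3[C@H]2C(=O)OC)cc(OC)c1OC | intermediate
8 | methyl acrylate (methyl prop-2-enoate) | C=CC(=O)OC | starting material
9 | methyl (2R,3R)-5-[(1E)-3-methoxy-3-oxoprop-1-en-1-yl]-2-(3,4,5-trimethoxyphenyl)-2,3-dihydro-1-benzofuran-3-carboxylate | COc1cc([C@@H]2Oc3ccc(/C=C/C(=O)OC)cc3[C@H]2C(=O)OC)cc(OC)c1OC | intermediate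
10 | (2E)-3-[(2R,3S)-3-(hydroxymethyl)-2-(3,4,5-trimethoxyphenyl)-2,3-dihydro-1-benzofuran-5-yl]prop-2-en-1-ol | COc1cc([C@@H]2Oc3ccc(/C=C/CO)cc3[C@H]2CO)cc(OC)c1OC | target

**Step count and risks**

Total step count: 7. Longest linear sequence: 7 steps (1 to 10).

Steps most likely to fail, each with a fallback:

1. Step 4 (carbene C–H insertion). What may go wrong: poor discrimination between the two enantiotopic benzylic hydrogens with this particular benzyl group, or diversion of the carbene to dimerisation or to addition to the trimethoxyphenyl ring. The fallback sets out from 4 and comes back at 7. It puts a chiral auxiliary on the ester so that any stereochemical leak becomes a separable diastereomer instead of an enantiomer. Compound 4 is saponified (LiOH, THF–H2O) to 2-{5-bromo-2-[(3,4,5-trimethoxyphenyl)methoxy]phenyl}acetic acid F1. Steglich esterification with the appropriate pantolactone enantiomer for the 2R series (DCC, DMAP, CH2Cl2) gives the 4,4-dimethyl-2-oxooxolan-3-yl arylacetate F2. Regitz diazo transfer (p-ABSA, DBU, MeCN) gives the corresponding pantolactonyl aryldiazoacetate F3. The insertion is then run with whichever of Rh2(S-PTTL)4 and Rh2(R-PTTL)4 is the matched partner of the auxiliary for the 2R series, or with achiral Rh2(OAc)4, to give the 4,4-dimethyl-2-oxooxolan-3-yl (2R,3S)-5-bromo-2-(3,4,5-trimethoxyphenyl)-2,3-dihydro-1-benzofuran-3-carboxylate F4, which is freed from its minor diastereomer by crystallisation or chromatography. NaOMe in MeOH then removes the auxiliary by transesterification and epimerises C3 in the same operation, to give 7.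

2. Step 5 (epimerisation at C3). What may go wrong: loss of configuration at C2 through β-elimination of the phenoxide from the ester enolate (ring opening to a 2-aryl cinnamate) and non-selective reclosure, or an equilibration that stalls. The fallback sets out from 6 and comes back at 10. It moves the epimerisation to the aldehyde oxidation level, where a tertiary amine is base enough. Compound 6 is reduced with i-Bu2AlH (1.1 equiv, toluene, −78 °C) to (2R,3S)-5-bromo-2-(3,4,5-trimethoxyphenyl)-2,3-dihydro-1-benzofuran-3-carbaldehyde F5. Et3N in CH2Cl2 at rt equilibrates it to the trans isomer, (2R,3R)-5-bromo-2-(3,4,5-trimethoxyphenyl)-2,3-dihydro-1-benzofuran-3-carbaldehyde F6. NaBH4 in MeOH gives [(2R,3S)-5-bromo-2-(3,4,5-trimethoxyphenyl)-2,3-dihydro-1-benzofuran-3-yl]methanol F7. Suzuki–Miyaura coupling of F7 with (2E)-3-(4,4,5,5-tetramethyl-1,3,2-dioxaborolan-2-yl)prop-2-en-1-ol (OC/C=C/B1OC(C)(C)C(C)(C)O1; Pd(dppf)Cl2, K3PO4, dioxane–H2O, 70 °C) then gives 10 directly.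

3. Step 6 (Heck reaction). What may go wrong: slow turnover with the electron-rich bromide, so that hydrodebromination and acrylate oligomerisation compete, or base-induced ring opening during long heating. The fallback sets out from 7 and comes back at 10. It changes the coupling to a transmetalation manifold and brings in the side chain at its final oxidation level. Suzuki–Miyaura coupling of 7 with (2E)-3-(4,4,5,5-tetramethyl-1,3,2-dioxaborolan-2-yl)prop-2-en-1-ol (Pd(dppf)Cl2, K3PO4, dioxane–H2O, 70 °C) gives methyl (2R,3R)-5-[(1E)-3-hydroxyprop-1-en-1-yl]-2-(3,4,5-trimethoxyphenyl)-2,3-dihydro-1-benzofuran-3-carboxylate F8. Reduction of the one remaining ester with i-Bu2AlH (CH2Cl2, −78 to 0 °C) gives 10.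

**Further compounds**

F1 | step 4 | 2-{5-bromo-2-[(3,4,5-trimethoxyphenyl)methoxy]phenyl}acetic acid | OC(=O)Cc1cc(Br)ccc1OCc1cc(OC)c(OC)c(OC)c1
F2 | step 4 | 4,4-dimethyl-2-oxooxolan-3-yl 2-{5-bromo-2-[(3,4,5-trimethoxyphenyl)methoxy]phenyl}acetate (one enantiomer; the SMILES of F2–F4 omit the configuration of the pantolactone stereocentre) | CC1(C)COC(=O)C1OC(=O)Cc1cc(Br)ccc1OCc1cc(OC)c(OC)c(OC)c1
F3 | step 4 | 4,4-dimethyl-2-oxooxolan-3-yl 2-{5-bromo-2-[(3,4,5-trimethoxyphenyl)methoxy]phenyl}-2-diazoacetate | CC1(C)COC(=O)C1OC(=O)C(=[N+]=[N-])c1cc(Br)ccc1OCc1cc(OC)c(OC)c(OC)c1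
F4 | step 4 | 4,4-dimethyl-2-oxooxolan-3-yl (2R,3S)-5-bromo-2-(3,4,5-trimethoxyphenyl)-2,3-dihydro-1-benzofuran-3-carboxylate | COc1cc([C@@H]2Oc3ccc(Br)cc3[C@@H]2C(=O)OC2C(=O)OCC2(C)C)cc(OC)c1OC
F5 | step 5 | (2R,3S)-5-bromo-2-(3,4,5-trimethoxyphenyl)-2,3-dihydro-1-benzofuran-3-carbaldehyde | COc1cc([C@@H]2Oc3ccc(Br)cc3[C@@H]2C=O)cc(OC)c1OC
F6 | step 5 | (2R,3R)-5-bromo-2-(3,4,5-trimethoxyphenyl)-2,3-dihydro-1-benzofuran-3-carbaldehyde | COc1cc([C@@H]2Oc3ccc(Br)cc3[C@H]2C=O)cc(OC)c1OC
F7 | step 5 | [(2R,3S)-5-bromo-2-(3,4,5-trimethoxyphenyl)-2,3-dihydro-1-benzofuran-3-yl]methanol | COc1cc([C@@H]2Oc3ccc(Br)cc3[C@H]2CO)cc(OC)c1OC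
F8 | step 6 | methyl (2R,3R)-5-[(1E)-3-hydroxyprop-1-en-1-yl]-2-(3,4,5-trimethoxyphenyl)-2,3-dihydro-1-benzofuran-3-carboxylate | COc1cc([C@@H]2Oc3ccc(/C=C/CO)cc3[C@H]2C(=O)OC)cc(OC)c1OC
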